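Retrosynthesis: the 5-O–CH3 bond is cut first (the phenol comes from a methyl ether), then the C2–C1' bond between pyranone ring C and ring B. Ring C is then opened at O1–C2 and C2–C3 (C2 traced to carbon disulfide, its sulfur kept as leaving group), and last the C4–C4a bond to an acetyl group on a tetramethoxybenzene.
Enabling feature: C2 is the β-carbon of the C4 enone and also carries O1, so a C2–SMe bond there is a vinylogous thioester open to palladium insertion. C1' lies between the methoxy-bearing C2' and C6', the carbon at which 1,3-dimethoxybenzene is lithiated and then zincated.
Forward order: ring A is bought fully oxygenated. Step 1 acetylates it with loss of the crowded ortho methyl group, steps 2–3 close ring C by CS2 annulation and S-methylation, step 4 zincates ring B, step 5 joins ring B to the A/C bicycle at C2–C1', and step 6 cleaves the 5-methyl ether under chelation control.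
Stereochemistry: none to set. The target has no stereocentre, no stereogenic double bond and, ring B being symmetrically 2',6'-disubstituted, no stereogenic axis.

Key step: step 5

Remark: flavone numbering is used throughout (ring C = O1, C2, C3, C4; ring A = C4a to C8a; ring B primed); equivalents are planned amounts.

Step 1
Reactants: 1 1,2,3,5-tetramethoxybenzene; 2 acetyl chloride
Product: 4 2-hydroxy-3,4,6-trimethoxyacetophenone, via 2,3,4,6-tetramethoxyacetophenone 3 (not isolated)
Conditions: AlCl3 (2.5 equiv), Et2O, 0 °C → rt; then ice/1 M HCl
Reagents that add atoms: none
Why: Friedel–Crafts acylation at C4 of 1 (C4 and C6 are equivalent, each ortho to two and para to one methoxy group) gives ketone 3 as its AlCl3 complex, and the same Lewis acid should then cleave the ortho methyl ether that is chelated to the carbonyl and forced out of plane between the acetyl group and a neighbouring methoxy group (chelation-assisted demethylation), leaving the ortho ether next to the ring hydrogen and the non-chelating ethers intact.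

Step 2
Reactants: 4 2-hydroxy-3,4,6-trimethoxyacetophenone; 5 carbon disulfide
Product: 7 4-hydroxy-5,7,8-trimethoxy-2H-chromene-2-thione, via 3-(2-hydroxy-3,4,6-trimethoxyphenyl)-3-oxopropanedithioic acid 6 (not isolated)
Conditions: CS2 (1.5 equiv), KOtBu (3 equiv), THF, 0 °C → rt; then 2 M HCl, 0 °C
Reagents that add atoms: none
Why: The phenoxide–enolate dianion of 4 attacks CS2 through carbon (Claisen-type dithiocarboxylation) to give the β-oxo dithioate 6 as its potassium salt, which should cyclise through the phenol oxygen with loss of H2S on acidification, the established annulation of 2-hydroxyacetophenones with CS2.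

Step 3
Reactants: 7 4-hydroxy-5,7,8-trimethoxy-2H-chromene-2-thione
Product: 8 5,7,8-trimethoxy-2-(methylsulfanyl)-4H-chromen-4-one
Conditions: MeI (1.2 equiv), K2CO3 (1.5 equiv), acetone, reflux
Reagents that add atoms: iodomethane, CI
Why: The ambident thioxo-enolate of 7 should be alkylated at its soft sulfur atom by the soft electrophile MeI (S-alkylation), which locks the 4-pyranone tautomer and gives the vinylogous thioester.

Step 4
Reactants: 9 1,3-dimethoxybenzene
Product: 11 (2,6-dimethoxyphenyl)zinc chloride, via (2,6-dimethoxyphenyl)lithium 10 (not isolated)
Conditions: n-BuLi (0.95 equiv), THF, 0 °C → rt; then ZnCl2 (1.1 equiv, THF), 0 °C → rt; solution titrated and used directly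
Reagents that add atoms: zinc chloride, Cl[Zn]Cl
Why: Directed ortho-metalation removes the proton at C2 between the two coordinating methoxy groups, and salt metathesis with a slight excess of ZnCl2 converts the aryllithium completely into the milder arylzinc chloride.

Step 5
Reactants: 8 5,7,8-trimethoxy-2-(methylsulfanyl)-4H-chromen-4-one; 11 (2,6-dimethoxyphenyl)zinc chloride
Product: 12 2-(2,6-dimethoxyphenyl)-5,7,8-trimethoxy-4H-chromen-4-one
Conditions: 11 (2 equiv), Pd(OAc)2 (5 mol %), SPhos (10 mol %), THF, 50 °C; then sat. aq NH4Cl
Reagents that add atoms: none
Why: SPhos-ligated zerovalent palladium, produced when a little of 11 reduces Pd(OAc)2, adds oxidatively into the C2–SMe bond of 8, a bond activated because C2 is the β-carbon of the C4 enone and also carries O1 (a vinylogous thioester). Zinc, being thiophilic, takes up the methanethiolate as MeSZnCl during transmetalation so that sulfur does not block the catalyst, and reductive elimination from the aryl(chromonyl)palladium species forms the C2–C1' bond. The closest known reaction type is the Pd(OAc)2/SPhos Negishi-type coupling of electron-poor heteroaryl methyl thioethers with organozinc halides, a copper-free relative of the Liebeskind–Srogl coupling. No ring is closed and no stereocentre or stereogenic axis is created, ring B being symmetric about the new bond. The selectivity required is substitution at C2 in preference to conjugate addition, attack at the C4 carbonyl or opening of the pyranone; the low nucleophilicity of an arylzinc chloride (no free aryllithium remains because ZnCl2 is in excess) secures this, while the bulky, electron-rich SPhos speeds both insertion into the C–S bond and reductive elimination of the di-ortho-substituted aryl group. An arylzinc is chosen because 2,6-dimethoxyphenylboronic acid would protodeboronate readily under basic coupling conditions.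

Step 6
Reactants: 12 2-(2,6-dimethoxyphenyl)-5,7,8-trimethoxy-4H-chromen-4-one
Product: 13 altisin (2-(2,6-dimethoxyphenyl)-5-hydroxy-7,8-dimethoxy-4H-chromen-4-one)
Conditions: BCl3 (1.5 equiv), CH2Cl2, −78 → 0 °C; then ice-water
Reagents that add atoms: none
Why: BCl3 binds the C4 carbonyl and the peri 5-methoxy oxygen in a six-membered chelate and chloride should remove only that methyl group (chelation-controlled regioselective ether cleavage), since none of the other four methoxy groups (C7, C8, C2', C6') can reach the carbonyl; hydrolysis of the borate releases the hydrogen-bonded 5-phenol.

Compound list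
1 | 1,2,3,5-tetramethoxybenzene | COc1cc(OC)c(OC)c(OC)c1 | starting material
2 | acetyl chloride | CC(=O)Cl | starting material
3 | 2,3,4,6-tetramethoxyacetophenone | CC(=O)c1c(OC)cc(OC)c(OC)c1OC | intermediate
4 | 2-hydroxy-3,4,6-trimethoxyacetophenone | CC(=O)c1c(OC)cc(OC)c(OC)c1O | intermediate
5 | carbon disulfide | S=C=S | starting material
6 | 3-(2-hydroxy-3,4,6-trimethoxyphenyl)-3-oxopropanedithioic acid (present as its potassium salt) | COc1cc(OC)c(OC)c(O)c1C(=O)CC(=S)S | intermediate
7 | 4-hydroxy-5,7,8-trimethoxy-2H-chromene-2-thione | S=c1cc(O)c2c(OC)cc(OC)c(OC)c2o1 | intermediate
8 | 5,7,8-trimethoxy-2-(methylsulfanyl)-4H-chromen-4-one | CSc1cc(=O)c2c(OC)cc(OC)c(OC)c2o1 | intermediate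
9 | 1,3-dimethoxybenzene | COc1cccc(OC)c1 | starting material
10 | (2,6-dimethoxyphenyl)lithium | [Li]c1c(OC)cccc1OC | intermediate
11 | (2,6-dimethoxyphenyl)zinc chloride | COc1cccc(OC)c1[Zn]Cl | intermediate
12 | 2-(2,6-dimethoxyphenyl)-5,7,8-trimethoxy-4H-chromen-4-one | COc1cccc(OC)c1-c1cc(=O)c2c(OC)cc(OC)c(OC)c2o1 | intermediate
13 | altisin, 2-(2,6-dimethoxyphenyl)-5-hydroxy-7,8-dimethoxy-4H-chromen-4-one | COc1cccc(OC)c1-c1cc(=O)c2c(O)cc(OC)c(OC)c2o1 | target

Total step count: 6.
Longest linear sequence: 5 steps (steps 1, 2, 3, 5, 6 from 1); step 4 is a one-step branch from 9.

Steps most likely to fail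

Step 5. What may go wrong: transmetalation and reductive elimination of the doubly ortho-substituted aryl group are slow, so that protodezincation, aryl homocoupling or thiolate poisoning of the catalyst overtakes C–C bond formation. The fallback sets out from 4 and comes back at 12. It brings in the ring B carbons as an acyl group and closes ring C by condensation instead of cross-coupling. Acetophenone 4 would be O-acylated with 2,6-dimethoxybenzoyl chloride (pyridine, DMAP, CH2Cl2) to give the ester 2-acetyl-3,5,6-trimethoxyphenyl 2,6-dimethoxybenzoate F1. Baker–Venkataraman acyl migration (LiN(SiMe3)2, THF, −78 °C → rt) should convert it into the diketone 1-(2,6-dimethoxyphenyl)-3-(2-hydroxy-3,4,6-trimethoxyphenyl)propane-1,3-dione F2. Cyclodehydration (cat. H2SO4, AcOH, 100 °C) should then close the pyranone to 12, which re-enters at step 6.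

Step 1. What may go wrong: site control in the ether cleavage is lost while acylation still runs with excess AlCl3. Either the second ortho methyl ether is cleaved as well, or the ortho ether next to the ring hydrogen is cleaved in place of the crowded one, which would lead on to the 5,6,7-oxygenated series. The fallback sets out from 1 and comes back at 4. It separates C–C bond formation from ether cleavage and introduces the acyl group by directed metalation instead of electrophilic substitution. Compound 1 would be lithiated at C4 between two methoxy groups (n-BuLi, THF, 0 °C) and the aryllithium acylated with N-methoxy-N-methylacetamide to give 3, now isolated and purified. One equivalent of BCl3 (CH2Cl2, −78 °C) should then cleave only the out-of-plane, chelated 2-methyl ether to give 4. No compound outside the list is made (F0). The substitution pattern of 4 should be checked before going on: its lone ring proton is expected to show NOE contacts to two methoxy groups, that of the unwanted isomer to one.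

Step 6. What may go wrong: over-cleavage, in which a second methyl group (the 8-ether next to O1 or one of the twisted ring B ethers) is lost on warming once the 5-ether is gone, or resistance of the boron chelate to hydrolysis. The fallback sets out from 8 and comes back at 13. It moves the demethylation in front of the coupling, so that ring B is never exposed to the Lewis acid. Thioether 8 would be treated with BCl3 (CH2Cl2, −78 → 0 °C) to give 5-hydroxy-7,8-dimethoxy-2-(methylsulfanyl)-4H-chromen-4-one F3. F3 would then be coupled with 11 (3 equiv, the first equivalent forming the zinc phenoxide) under the Pd(OAc)2/SPhos conditions of step 5 to give 13 directly.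

Further compounds
F1 | step 5 | 2-acetyl-3,5,6-trimethoxyphenyl 2,6-dimethoxybenzoate | CC(=O)c1c(OC)cc(OC)c(OC)c1OC(=O)c1c(OC)cccc1OC
F2 | step 5 | 1-(2,6-dimethoxyphenyl)-3-(2-hydroxy-3,4,6-trimethoxyphenyl)propane-1,3-dione | COc1cc(OC)c(OC)c(O)c1C(=O)CC(=O)c1c(OC)cccc1OC
F0 | step 1 | none | none
F3 | step 6 | 5-hydroxy-7,8-dimethoxy-2-(methylsulfanyl)-4H-chromen-4-one | CSc1cc(=O)c2c(O)cc(OC)c(OC)c2o1
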